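## Analysis of the target

CNP0241001.1 is a daucane sesquiterpenoid: a cyclopentane (C1–C5) fused through the C1–C5 bond to a cycloheptane (C1, C5–C10), with O6 esterified by 4-hydroxybenzoic acid. Daucane numbering is used throughout: C1 is the methyl-bearing fusion carbon, C4 the isopropyl carbinol, C5 the fusion CH, C6 the ester carbon, C7 the ketone, C8 the methyl carbinol, C9 the CHOH and C10 the CH2; β is the face of the C1 methyl. There are six stereocentres, (1R,4R,5S,6R,8S,9S). The ring fusion is trans (C1 methyl β, H5 α), the C4 hydroxyl is β (cis to the C1 methyl, trans to H5), and the oxygens at C6, C8 and C9 are all α. The sensitive groups are the α-acyloxy ketone at C6/C7 (epimerisation, acyl migration), the tertiary α-ketol C8(OH)–C7(=O) (α-ketol shift), the β-hydroxy ketone C9(OH)/C7 (retro-aldol), two tertiary alcohols and a free phenol. The synthesis is hard because C5 lies between two fully substituted carbons (C1 and C4) and because five contiguous ring carbons, C5 to C9, are functionalised on a flexible seven-membered ring. The strategy rests on one feature: the fifteen skeletal carbons are an unbroken head-to-tail farnesyl chain closed by only two bonds, C1–C10 and C4–C5, and the oxygens sit at or next to the two olefins (C4=C5, C8=C9) that such a closure leaves behind.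

## Retrosynthetic reasoning

**18 ⇒ 17 ⇒ 16.** The last two operations cut no skeletal bond: the phenol is unmasked from benzyl ether 17 by hydrogenolysis, and 17 comes from 16 by acid removal of the acetonide and the silyl ether. These come last because the free α-ketol, the β-hydroxy ketone and the phenol would not survive the bases and oxidants used earlier.

**16 ⇒ 14 + 15.** The ester C(=O)–O6 bond is cut. It is the only convergent bond in the molecule, and in 14 O6 is the only free hydroxyl, so acyl chloride 15 has no competing site.

**14 ⇒ 13.** The C6–O bond is cut. C6 is α to the C7 ketone and C8 carries no hydrogen, so the enolate of 13 can only form toward C6. The forward step has to bring the oxygen in from the α face.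

**13 ⇒ 12 ⇒ 11.** The acetonide is removed and the C5–H and C6–H bonds are cut back to enone 11. C5 is the stereocentre that ordinary reagents would set wrongly, since they would approach the convex β face and give the cis-fused ring system. The α-diol at C8/C9 in 11 is used as the handle that carries hydrogen to the α face.

**11 ⇒ 10 ⇒ 9.** The C8–O and C9–O bonds are cut back to the C8=C9 olefin of dienone 10, and the silyl ether is cut back to alcohol 9. A syn diol on the face opposite the C1 methyl is what a sterically controlled osmium dihydroxylation should give, and the second olefin, C5=C6, is too encumbered to compete.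

**9 ⇒ 8 ⇒ 7 ⇒ 6.** The γ-hydroxy enone of 9 is the ring-opened form of a β,γ-epoxy ketone, so O4 is reconnected to C5 to give 8. The ketone of 8 is traced to allylic alcohol 7 and the C7–O bond is cut to give 6. Placing the C7 carbonyl (needed in the target anyway) before the epoxide opening means the tetrasubstituted epoxide can open only toward C6; a plain base-induced isomerisation would have to choose between C6–H, C3–H and the isopropyl C–H. C7 is the ring methylene next to the more substituted end of the C8=C9 olefin, the normal site of a Riley oxidation.

**6 ⇒ 5 ⇒ 4.** Both C–O bonds of the epoxide are cut back to the C4=C5 olefin of daucene 4. The epoxide must be β (C4–O cis to the C1 methyl), whereas direct oxygen transfer is expected on the opposite face. The oxygen is therefore brought in by anti addition (bromohydrin 5) and ring closure.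

**4 ⇒ 3.** The key disconnection cuts C1–C10 and C4–C5. These are the only two bonds of the skeleton that are not part of a head-to-tail C15 chain, so cutting them removes both rings and the quaternary stereocentre at once and leaves the achiral diphosphate 3. The forward reaction must fold the chain, close a seven- and a five-membered ring, fix C1 and terminate as the diene.

**3 ⇒ 2 ⇒ 1.** The C–O bond of the diphosphate ester is cut back to allylic bromide 2 and then to farnesol 1.

## Alternatives that were turned down

**Alternative 1:** Claisen ring expansion. The C1–C10 bond is disconnected and C6–O is reconnected, so that the seven-membered ring arises from a [3,3] shift of an allyl vinyl ether array C10=C9–O–C6–C5=C1 held in a furanoid ring. Heating would give A1, a daucane-type 5-en-9-one with a C7,C8 acetonide and a C4 ketal.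
- For: ring, quaternary C1 and the C5=C6 olefin come from one concerted step with chirality transfer, the C7 and C8 oxygens arrive with fixed configuration, and no enzyme has to be found. On these points it is stronger than the chosen route, whose C8/C9 diol depends on substrate control.
- Against: A1 has no isopropyl group. It would have to be added to the C4 ketone, an enolisable cyclopentanone beside a ring-fusion olefin, with a β-hydride-bearing secondary nucleophile and unsecured facial control. The oxidation levels at C7 and C9 are the reverse of those in the target. C5=C6 still has to become H5α/O6α. The rearrangement substrate is itself a long synthesis.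
- Comparison: the chosen route offers all fifteen carbons, both rings and C1 in one operation from a two-step precursor, with the isopropyl group already in place.

**Alternative 2:** Conjugate methylation–aldol. The C1–CH3 and C5–C6 bonds are disconnected. Copper-catalysed asymmetric addition of a methylaluminium reagent to enone A2, with trapping of the aluminium enolate by a three-carbon enal, would give A3.
- For: quaternary C1 is made by asymmetric catalysis, O6 is installed at once, and C5 is α to a ketone and so can be equilibrated. That is a cleaner answer to the ring-fusion hydrogen than the directed hydrogenation used here.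
- Against: β-substituted cyclopentenones are the weakest substrate class for this addition. The aldol step can give four C5/C6 diastereomers and competes with conjugate addition to the enal. The seven-membered ring, the C8 methyl, the C8/C9 diol, the C7 ketone and the isopropyl carbinol (on a β-hydroxy ketone prone to retro-aldol) all remain to be built.
- Comparison: the step count would be roughly double; the chosen route trades the C5 advantage for a finished carbon skeleton.

**Alternative 3:** Carbenoid C–H insertion. The C4–C5 bond is disconnected. A rhodium carbenoid from diazo ketone A4 would insert into the C4–H bond next to the silyloxy group and give A5, a daucane 7-en-6-one with the C4 silyl ether.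
- For: insertion goes with retention, so the tertiary C4 centre is derived from an easily made secondary carbinol. This is more secure than the facial bias of a bromonium ion on which the chosen route depends at C4. The isopropyl group is present, and the C6 carbonyl lets C5 be equilibrated.
- Against: A4 already needs an enantioselective synthesis of a cycloheptenone with quaternary C1, which is exactly what the cyclase supplies. Diazo transfer next to a quaternary carbon is awkward, and other C–H bonds compete. The oxygenation of A5 is displaced by one carbon (C6 ketone and C7=C8 instead of C6 ester, C7 ketone and C8/C9 diol), which costs a carbonyl transposition and an olefin shift.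
- Comparison: the chosen route places both olefins where the oxygens are needed and is much shorter.

Key step: step 3

Assumption: a class 1 sesquiterpene cyclase that releases (1R)-daucene 4 as its main product is available after screening of daucene/carotol-type synthases; 3 is handled as its ammonium salt; 15 is purchased.

## Route

Step 1
Reactants: 1 (2E,6E)-farnesol
Product: 2 (2E,6E)-farnesyl bromide
Conditions: PBr3 (0.4 equiv), Et2O, −10 → 0 °C; used crude
Reagents that add atoms: phosphorus tribromide, BrP(Br)Br
Why: Bromination of a primary allylic alcohol through its phosphite ester; at low temperature the (2E) geometry is kept and no allylic transposition is expected.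

Step 2
Reactants: 2 (2E,6E)-farnesyl bromide
Product: 3 (2E,6E)-farnesyl diphosphate (isolated as the tris-ammonium salt, drawn as the free acid)
Conditions: (n-Bu4N)3HP2O7 (2 equiv), MeCN, rt; cation-exchange resin (NH4+ form), then cellulose chromatography
Reagents that add atoms: tris(tetrabutylammonium) hydrogen diphosphate, CCCC[N+](CCCC)(CCCC)CCCC.CCCC[N+](CCCC)(CCCC)CCCC.CCCC[N+](CCCC)(CCCC)CCCC.OP(=O)([O-])OP(=O)([O-])[O-]
Why: SN2 displacement of the primary allylic bromide by the diphosphate anion, the standard entry to allylic diphosphates; ion exchange gives a water-soluble enzyme substrate.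

Step 3
Reactants: 3 (2E,6E)-farnesyl diphosphate
Product: 4 daucene, (1R)-dauca-4,8-diene
Conditions: recombinant daucene-forming class 1 sesquiterpene cyclase, MgCl2 (10 mM), HEPES buffer pH 7.5, dithiothreitol, 30 °C, pentane overlay
Reagents that add atoms: none
Why: Magnesium-assisted ionisation of the diphosphate gives the farnesyl cation, which collapses to nerolidyl diphosphate and re-ionises as the cisoid allyl cation so that C8=C9 can become a ring cis-olefin. The central olefin attacks the allyl terminus (bond C1–C10, a 7-endo closure with respect to that olefin), and the charge developing at C5 is taken up at once by the distal olefin in a 5-exo closure (bond C4–C5), leaving the isopropyl cation. A 1,2-hydride shift from C4 and loss of the C5 proton then give the C4=C5 olefin. The closest known reaction type is the cation–olefin cyclisation of farnesyl diphosphate by class 1 sesquiterpene synthases of the daucene/carotol family. The only stereocentre that survives, quaternary C1, is fixed by the fold that the active site imposes on the achiral chain; C5 is set only transiently and erased by the deprotonation. The step needs 1,7- rather than 1,6- or 1,10-closure, a single enantiomeric fold, and termination by deprotonation at C5 rather than water capture; the head-to-tail order of 3 only makes these bonds possible, so all of the selectivity rests on the enzyme.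

Step 4
Reactants: 4 daucene
Product: 6 β-epoxide of daucene (4β,5β-epoxydauc-8-ene), via trans-bromohydrin 5 (not isolated)
Conditions: N-bromosuccinimide (1.05 equiv), THF/H2O (4:1), 0 °C; then K2CO3, MeOH, rt
Reagents that add atoms: water, O (N-bromosuccinimide, O=C1CCC(=O)N1Br, puts bromine into intermediate 5 only)
Why: Bromohydrin formation and intramolecular Williamson closure; the tetrasubstituted C4=C5 bond is the more nucleophilic olefin, and the bromonium ion is expected on the α face, away from the C1 methyl, as with angularly methylated ring-fusion olefins. Water opens it anti from the β face and either regioisomeric trans-bromohydrin closes to the same epoxide, so the C4–O bond is set β.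

Step 5
Reactants: 6 β-epoxide of daucene
Product: 7 4β,5β-epoxydauc-8-en-7α-ol
Conditions: SeO2 (0.3 equiv), t-BuOOH (in decane, 2.5 equiv), CH2Cl2, 0 °C → rt
Reagents that add atoms: tert-butyl hydroperoxide, CC(C)(C)OO (oxygen relayed through selenium dioxide, O=[Se]=O)
Why: Riley allylic oxidation (ene reaction, then [2,3]-shift); it attacks the ring methylene next to the more substituted olefin carbon C8, that is C7, and returns the double bond to C8=C9. The C7 configuration (α expected) is of no consequence because C7 is oxidised in the next step, and any enone 8 formed directly is carried along.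

Step 6
Reactants: 7 4β,5β-epoxydauc-8-en-7α-ol
Product: 9 dienone (4β-hydroxydauca-5,8-dien-7-one), via epoxy enone 8 (not isolated)
Conditions: Dess–Martin periodinane, CH2Cl2, 0 °C; then DBU (3 equiv), rt
Reagents that add atoms: none
Why: Alcohol oxidation gives the β,γ-epoxy enone 8, whose only α-hydrogens are at C6; DBU then opens the epoxide at C5 by E1cB elimination, which fixes the new olefin at C5=C6 and leaves the C4–O bond, and so the β-carbinol, untouched.

Step 7
Reactants: 9 4β-hydroxydauca-5,8-dien-7-one
Product: 10 4β-(triethylsilyloxy)dauca-5,8-dien-7-one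
Conditions: Et3SiOTf, 2,6-lutidine, CH2Cl2, −78 → 0 °C
Reagents that add atoms: triethylsilyl trifluoromethanesulfonate, CC[Si](CC)(CC)OS(=O)(=O)C(F)(F)F
Why: Silylation of a hindered tertiary alcohol with a silyl triflate; the ether removes the only β-face hydroxyl so that it cannot steer the later hydrogenation.

Step 8
Reactants: 10 4β-(triethylsilyloxy)dauca-5,8-dien-7-one
Product: 11 8α,9α-dihydroxy-4β-(triethylsilyloxy)dauc-5-en-7-one
Conditions: OsO4 (5 mol %), N-methylmorpholine N-oxide (2 equiv), acetone/H2O, rt
Reagents that add atoms: N-methylmorpholine N-oxide, C[N+]1([O-])CCOCC1; water, O (both oxygens are transferred through OsO4)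
Why: Catalytic syn-dihydroxylation; C5=C6 lies between two fully substituted carbons and should be left alone. OsO4 should add to C8=C9 from the α face because the pseudo-axial C1 methyl covers the β face at C9, which sets C8 and C9 together.

Step 9
Reactants: 11 8α,9α-dihydroxy-4β-(triethylsilyloxy)dauc-5-en-7-one
Product: 12 8α,9α-dihydroxy-4β-(triethylsilyloxy)-5αH-daucan-7-one
Conditions: [Ir(cod)(PCy3)(py)]PF6 (10 mol %), H2 (1 atm), CH2Cl2, rt
Reagents that add atoms: none
Why: Hydroxyl-directed homogeneous hydrogenation; the cationic iridium centre is held by the α-hydroxyls at C8/C9 and delivers both hydrogens to the α face of C5=C6. This gives H5 α (trans ring fusion) against the intrinsic steric preference, and the silyl ether at O4 does not coordinate.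

Step 10
Reactants: 12 8α,9α-dihydroxy-4β-(triethylsilyloxy)-5αH-daucan-7-one
Product: 13 8α,9α-(isopropylidenedioxy)-4β-(triethylsilyloxy)-5αH-daucan-7-one
Conditions: 2,2-dimethoxypropane, pyridinium p-toluenesulfonate (cat.), CH2Cl2, rt
Reagents that add atoms: 2,2-dimethoxypropane, COC(C)(C)OC
Why: Acid-catalysed transacetalisation of the cis-8,9-diol to the five-membered acetonide; it shuts off α-ketol and retro-aldol pathways during enolate chemistry and leaves O6 as the only hydroxyl to be acylated later.

Step 11
Reactants: 13 8α,9α-(isopropylidenedioxy)-4β-(triethylsilyloxy)-5αH-daucan-7-one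
Product: 14 6α-hydroxy-8α,9α-(isopropylidenedioxy)-4β-(triethylsilyloxy)-5αH-daucan-7-one
Conditions: KN(SiMe3)2, THF, −78 °C; 2-(phenylsulfonyl)-3-phenyloxaziridine, −78 °C; NH4Cl (aq)
Reagents that add atoms: 2-(phenylsulfonyl)-3-phenyloxaziridine, O=S(=O)(c1ccccc1)N1OC1c1ccccc1
Why: Davis enolate oxidation; C8 is fully substituted, so the ketone can enolise only toward C6. The oxidant should approach from the α face, beside the axial H5 and away from the axial C1 methyl and the C4 silyloxy group, giving the 6α-alcohol.

Step 12
Reactants: 14 6α-hydroxy-8α,9α-(isopropylidenedioxy)-4β-(triethylsilyloxy)-5αH-daucan-7-one; 15 4-(benzyloxy)benzoyl chloride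
Product: 16 6α-[4-(benzyloxy)benzoyloxy]-8α,9α-(isopropylidenedioxy)-4β-(triethylsilyloxy)-5αH-daucan-7-one
Conditions: Et3N, DMAP (cat.), CH2Cl2, 0 °C
Reagents that add atoms: 4-(benzyloxy)benzoyl chloride, O=C(Cl)c1ccc(OCc2ccccc2)cc1
Why: DMAP-catalysed acylation of the only free hydroxyl by an aroyl chloride; low temperature and short contact with base limit epimerisation at C6.

Step 13
Reactants: 16 6α-[4-(benzyloxy)benzoyloxy]-8α,9α-(isopropylidenedioxy)-4β-(triethylsilyloxy)-5αH-daucan-7-one
Product: 17 6α-[4-(benzyloxy)benzoyloxy]-4β,8α,9α-trihydroxy-5αH-daucan-7-one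
Conditions: 1 M HCl (aq), THF, rt
Reagents that add atoms: none
Why: Aqueous acid hydrolyses the acetonide and the tertiary silyl ether in one operation while the aryl ester and the benzyl ether are stable; base is avoided because of the α-ketol and the α-acyloxy ketone.

Step 14
Reactants: 17 6α-[4-(benzyloxy)benzoyloxy]-4β,8α,9α-trihydroxy-5αH-daucan-7-one
Product: 18 CNP0241001.1, 6α-(4-hydroxybenzoyloxy)-4β,8α,9α-trihydroxy-5αH-daucan-7-one
Conditions: H2 (1 atm), Pd/C (10 %), EtOAc, rt
Reagents that add atoms: none
Why: Hydrogenolysis of the benzyl aryl ether under neutral conditions; nothing else in 17 is reducible at one atmosphere of hydrogen.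

## Compound list

1 | (2E,6E)-farnesol | CC(C)=CCC/C(C)=C/CC/C(C)=C/CO | starting material
2 | (2E,6E)-farnesyl bromide | CC(C)=CCC/C(C)=C/CC/C(C)=C/CBr | intermediate
3 | (2E,6E)-farnesyl diphosphate (free acid drawn) | CC(C)=CCC/C(C)=C/CC/C(C)=C/COP(=O)(O)OP(=O)(O)O | intermediate
4 | daucene, (1R)-dauca-4,8-diene | CC(C)C1=C2CCC(C)=CC[C@@]2(C)CC1 | intermediate
5 | 5α-bromodauc-8-en-4β-ol (trans-bromohydrin, not isolated) | CC(C)[C@]1(O)CC[C@]2(C)CC=C(C)CC[C@]21Br | intermediate
6 | 4β,5β-epoxydauc-8-ene | CC(C)[C@]12CC[C@]3(C)CC=C(C)CC[C@@]31O2 | intermediate
7 | 4β,5β-epoxydauc-8-en-7α-ol | CC(C)[C@]12CC[C@]3(C)CC=C(C)[C@H](O)C[C@@]31O2 | intermediate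
8 | 4β,5β-epoxydauc-8-en-7-one (not isolated) | CC(C)[C@]12CC[C@]3(C)CC=C(C)C(=O)C[C@@]31O2 | intermediate
9 | 4β-hydroxydauca-5,8-dien-7-one | CC(C)[C@]1(O)CC[C@]2(C)CC=C(C)C(=O)C=C21 | intermediate
10 | 4β-(triethylsilyloxy)dauca-5,8-dien-7-one | CC(C)[C@]1(O[Si](CC)(CC)CC)CC[C@]2(C)CC=C(C)C(=O)C=C21 | intermediate
11 | 8α,9α-dihydroxy-4β-(triethylsilyloxy)dauc-5-en-7-one | CC(C)[C@]1(O[Si](CC)(CC)CC)CC[C@]2(C)C[C@H](O)[C@](C)(O)C(=O)C=C21 | intermediate
12 | 8α,9α-dihydroxy-4β-(triethylsilyloxy)-5αH-daucan-7-one | CC(C)[C@]1(O[Si](CC)(CC)CC)CC[C@]2(C)C[C@H](O)[C@](C)(O)C(=O)C[C@H]21 | intermediate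
13 | 8α,9α-(isopropylidenedioxy)-4β-(triethylsilyloxy)-5αH-daucan-7-one | CC(C)[C@]1(O[Si](CC)(CC)CC)CC[C@]2(C)C[C@@H]3OC(C)(C)O[C@]3(C)C(=O)C[C@H]21 | intermediate
14 | 6α-hydroxy-8α,9α-(isopropylidenedioxy)-4β-(triethylsilyloxy)-5αH-daucan-7-one | CC(C)[C@]1(O[Si](CC)(CC)CC)CC[C@]2(C)C[C@@H]3OC(C)(C)O[C@]3(C)C(=O)[C@H](O)[C@H]21 | intermediate
15 | 4-(benzyloxy)benzoyl chloride | O=C(Cl)c1ccc(OCc2ccccc2)cc1 | starting material
16 | 6α-[4-(benzyloxy)benzoyloxy]-8α,9α-(isopropylidenedioxy)-4β-(triethylsilyloxy)-5αH-daucan-7-one | CC(C)[C@]1(O[Si](CC)(CC)CC)CC[C@]2(C)C[C@@H]3OC(C)(C)O[C@]3(C)C(=O)[C@H](OC(=O)c4ccc(OCc5ccccc5)cc4)[C@H]21 | intermediate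
17 | 6α-[4-(benzyloxy)benzoyloxy]-4β,8α,9α-trihydroxy-5αH-daucan-7-one | CC(C)[C@]1(O)CC[C@]2(C)C[C@H](O)[C@](C)(O)C(=O)[C@H](OC(=O)c3ccc(OCc4ccccc4)cc3)[C@H]21 | intermediate
18 | CNP0241001.1, 6α-(4-hydroxybenzoyloxy)-4β,8α,9α-trihydroxy-5αH-daucan-7-one | CC(C)[C@]1(O)CC[C@]2(C)C[C@H](O)[C@](C)(O)C(=O)[C@H](OC(=O)c3ccc(O)cc3)[C@H]21 | target

## Step count and least certain steps

Total step count: 14. Longest linear sequence: 14 steps (1 → 18); 15 is purchased.

**Step 3 (key step).** The cyclase may terminate by water capture or by a different deprotonation, may fold the chain in the other enantiomeric sense, or may turn over poorly because the volatile, hydrophobic product inhibits it. Fallback, from 3 back to 4: a carotol synthase, which hydrates the same bicyclic cation after a second hydride shift, would give carotol F1. Chemical dehydration of the tertiary C5 alcohol toward C4 (SOCl2, pyridine) would then return to 4. This replaces the enzymatic termination by a chemical one.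

**Step 4.** Facial discrimination at the C4=C5 bond could be weak or reversed, because only the C1 methyl and the C10 methylene distinguish the two faces. Loss of a proton from the bromonium ion (allylic bromination) may also compete with water capture. Fallback, from 4 directly to 6: oxygen-atom transfer with a peracid or dimethyldioxirane, which places the epoxide on the face the electrophile attacks rather than on the opposite one. Of the two complementary modes, one should favour 6 unless the faces are indistinguishable; in that case the diastereomeric epoxides would have to be separated. This fallback makes no new compound (F0).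

**Step 5.** Acid-promoted opening of the tetrasubstituted epoxide, possibly by the new C7 hydroxyl, and competing oxidation of the C8 methyl could erode the Riley oxidation. Fallback, from 6 back to 9: the epoxide is first isomerised by syn-elimination with Et2Al(TMP) (from LiTMP and Et2AlCl) to dauca-5,8-dien-4β-ol F2. Its doubly allylic C7 methylene is then oxidised with SeO2/t-BuOOH to dauca-5,8-diene-4β,7α-diol F3, and MnO2 gives 9. No epoxide is then exposed to the oxidant, at the price of a regiochemical question (C6–H against C3–H) in the isomerisation.

**Step 9.** The conjugated olefin, whose C5 lies between two quaternary carbons, may fail to bind the iridium centre, or undirected reduction from the β face may give the cis-fused ketone. Fallback, from 11 back to 16, moves hydrogen to C5 by stereospecific 1,3-transfer from C7: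
- Me4NBH(OAc)3 (MeCN/AcOH) delivers hydride from the α-hydroxyls (Evans–Saksena reduction) and gives 4β-(triethylsilyloxy)dauc-5-ene-7β,8α,9α-triol F4.
- Acetonide formation on the cis-8,9-diol gives 8α,9α-(isopropylidenedioxy)-4β-(triethylsilyloxy)dauc-5-en-7β-ol F5, and formylation gives its 7β-formate F6.
- Pd(OAc)2/PBu3 in refluxing THF ionises the formate from the α face and the palladium hydride formed by decarboxylation is passed to C5 on that face (Tsuji-type formate hydrogenolysis), giving 8α,9α-(isopropylidenedioxy)-4β-(triethylsilyloxy)-5αH-dauc-6-ene F7.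
- OsO4/N-methylmorpholine N-oxide gives 8α,9α-(isopropylidenedioxy)-4β-(triethylsilyloxy)-5αH-daucane-6α,7α-diol F8.
- Acylation with 15 at the less hindered O6 gives 6α-[4-(benzyloxy)benzoyloxy]-8α,9α-(isopropylidenedioxy)-4β-(triethylsilyloxy)-5αH-daucan-7α-ol F9, and Dess–Martin oxidation gives 16.

**Step 11.** Approach of the oxidant from the β face (the α face carries the acetonide oxygen at C8) or epimerisation of the α-ketol alkoxide could give the wrong C6 configuration. Fallback, from 13 back to 16: if the 6β-hydroxy epimer of 14 F10 is formed, it is esterified under Mitsunobu conditions (PPh3, diisopropyl azodicarboxylate, 4-(benzyloxy)benzoic acid). The activated α-keto carbinol is displaced with inversion, which gives 16 directly and replaces step 12.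

## Further compounds

F1 | step 3 | carotol (dauc-8-en-5-ol) | CC1=CC[C@]2(CC[C@@H]([C@]2(CC1)O)C(C)C)C
F0 | step 4 | none | none
F2 | step 5 | dauca-5,8-dien-4β-ol | CC(C)[C@]1(O)CC[C@]2(C)CC=C(C)CC=C21
F3 | step 5 | dauca-5,8-diene-4β,7α-diol | CC(C)[C@]1(O)CC[C@]2(C)CC=C(C)[C@H](O)C=C21
F4 | step 9 | 4β-(triethylsilyloxy)dauc-5-ene-7β,8α,9α-triol | CC(C)[C@]1(O[Si](CC)(CC)CC)CC[C@]2(C)C[C@H](O)[C@](C)(O)[C@@H](O)C=C21
F5 | step 9 | 8α,9α-(isopropylidenedioxy)-4β-(triethylsilyloxy)dauc-5-en-7β-ol | CC(C)[C@]1(O[Si](CC)(CC)CC)CC[C@]2(C)C[C@@H]3OC(C)(C)O[C@]3(C)[C@@H](O)C=C21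
F6 | step 9 | 8α,9α-(isopropylidenedioxy)-4β-(triethylsilyloxy)dauc-5-en-7β-yl formate | CC(C)[C@]1(O[Si](CC)(CC)CC)CC[C@]2(C)C[C@@H]3OC(C)(C)O[C@]3(C)[C@@H](OC=O)C=C21
F7 | step 9 | 8α,9α-(isopropylidenedioxy)-4β-(triethylsilyloxy)-5αH-dauc-6-ene | CC(C)[C@]1(O[Si](CC)(CC)CC)CC[C@]2(C)C[C@@H]3OC(C)(C)O[C@]3(C)C=C[C@H]21
F8 | step 9 | 8α,9α-(isopropylidenedioxy)-4β-(triethylsilyloxy)-5αH-daucane-6α,7α-diol | CC(C)[C@]1(O[Si](CC)(CC)CC)CC[C@]2(C)C[C@@H]3OC(C)(C)O[C@]3(C)[C@H](O)[C@H](O)[C@H]21
F9 | step 9 | 6α-[4-(benzyloxy)benzoyloxy]-8α,9α-(isopropylidenedioxy)-4β-(triethylsilyloxy)-5αH-daucan-7α-ol | CC(C)[C@]1(O[Si](CC)(CC)CC)CC[C@]2(C)C[C@@H]3OC(C)(C)O[C@]3(C)[C@H](O)[C@H](OC(=O)c4ccc(OCc5ccccc5)cc4)[C@H]21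
F10 | step 11 | 6β-hydroxy-8α,9α-(isopropylidenedioxy)-4β-(triethylsilyloxy)-5αH-daucan-7-one | CC(C)[C@]1(O[Si](CC)(CC)CC)CC[C@]2(C)C[C@@H]3OC(C)(C)O[C@]3(C)C(=O)[C@@H](O)[C@H]21
A1 | alternative 1 | daucane-type 5-en-9-one with C7,C8 acetonide and C4 dioxolane | C1COC2(O1)CC[C@]3(C)CC(=O)[C@]4(C)OC(C)(C)O[C@@H]4C=C23
A2 | alternative 2 | 3-(1,3-dioxolan-2-ylmethyl)cyclopent-2-en-1-one | O=C1CCC(CC2OCCO2)=C1
A3 | alternative 2 | 2-(1-hydroxyallyl)-3-methyl-3-(1,3-dioxolan-2-ylmethyl)cyclopentanone | O=C1CC[C@](C)(CC2OCCO2)[C@H]1[C@@H](O)C=C
A4 | alternative 3 | 7-diazo-3,6-dimethyl-6-[3-(tert-butyldimethylsilyloxy)-4-methylpentyl]cyclohept-2-en-1-one | CC(C)[C@H](O[Si](C)(C)C(C)(C)C)CC[C@]1(C)CCC(C)=CC(=O)C1=[N+]=[N-]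
A5 | alternative 3 | daucane 7-en-6-one with C4 tert-butyldimethylsilyl ether | CC(C)[C@]1(O[Si](C)(C)C(C)(C)C)CC[C@]2(C)CCC(C)=CC(=O)[C@H]21
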